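- If target is made from substrate and then lost in its turn, I need two half-lives, the substrate's and the target's, and these two, held against the asked time and taken with the yield, tell me how much target stands at that time.

| flask | substrate | capture agent | remark | time |
|---|---|---|---|---|
| beta | 8.000 × 10⁻⁵ M | 1.3 mM | run made earlier |  |
| eta | 8.000 × 10⁻⁵ M | 4 mM | run made earlier |  |
| elm | 8.0 × 10⁻⁵ M | 2.00 mM |  | 4.0 min |
| oak | 2.0 × 10⁻⁴ M | 2.00 mM |  | 4.0 min |
| birch | 6.0 × 10⁻⁴ M | 2.00 mM |  | 4.0 min |
| cedar | 0.0020 M | 2.00 mM |  | 4.0 min |
| larch | 0.0060 M | 2.00 mM |  | 4.0 min |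

| run | time / s | target / % | substrate / % |
|---|---|---|---|
| beta | 10.0 | 10.9 | 82.7 |
| beta | 20.0 | 22.0 | 69.8 |
| beta | 40.0 | 39.7 | 48.2 |
| beta | 60.0 | 49.6 | 33.1 |
| beta | 80.0 | 54.9 | 23.1 |
| eta | 10.0 | 10.2 | 83.3 |
| eta | 20.0 | 21.1 | 69.8 |
| eta | 40.0 | 37.4 | 48.4 |
| eta | 60.0 | 47.5 | 32.6 |
| eta | 80.0 | 51.6 | 23.2 |

(each reading ± 0.5 percentage points)

- "hardly changes" means that all values lie within two and a half points (for a concentration: within two and a half percent of the largest)

- [target] at the end for elm, oak, birch, cedar, larch, in this order
- the shape of the row from first to last (falls, then rises / rises all the way / falls all the way / hardly changes / rises, then falls)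

- Substrate in the beta run falls to 23.1 % by 80.0 s, which gives a half-life of 37.8 s, and the eta run, with 4 mM of capture agent instead of 1.3 mM, shows 23.2 %.
- Target at that time is lower in eta, 51.6 % against 54.9 %, so I treat the capture agent as a small drain rather than an ingredient, put no cap at its charge, and take the target's loss as pseudo-first-order.
- Let s and x be the fractions of substrate and of target surviving 40.0 s: the target then goes as x to the power m minus s to the power m after m such intervals, so the reading at twice that time over the first reading is x + s, and the unknown yield cancels.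
- This gives x = 0.901 in beta and 0.896 in eta, so the target's half-life is 258 s, longer than the substrate's by a factor 6.83.
- With m = 6.00, the share comes to 49.5 % for beta and 45.7 % for eta, and between them, at the charge of 2.00 mM, I get the end share f = 48.5 %, the part of the substrate charged that stands as target at the asked time.
- Both runs hold 8.000 × 10⁻⁵ M of substrate, so I assume f carries over unchanged, and my row rises all the way from 3.88 × 10⁻⁵ M in elm to 0.00291 M in larch.
- The forecast differs at the end, giving 3.000 × 10⁻⁵ M for elm, 7.600 × 10⁻⁴ M for cedar and 6.500 × 10⁻⁴ M for larch, with the shape rises, then falls, since “the agent is stoichiometric”.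

    open intermediate ⇌ target (K = 9.10, k = 0.360 /s)
    open intermediate → side product (k = 0.0180 /s)
    substrate → open intermediate (k = 0.0180 /s)
    open intermediate + capture agent → trapped intermediate (k = 3.80 /M/s)
    2 substrate → self-condensation product (k = 3.40 /M/s)
    open intermediate ⇌ isomer of the product (K = 120, k = 0.00630 /s)

- The flask gives 3.82 × 10⁻⁵ M, 9.34 × 10⁻⁵ M, 2.61 × 10⁻⁴ M, 7.15 × 10⁻⁴ M and 0.00149 M, so the row rises all the way. Elm holds 47.8 % of its charge as target, next to f of 48.5 %. In larch at 4.00 min, self-condensation product stands at 47.8 % of the substrate charged, each unit of it holding two substrate. Applied to the rest of that charge, f gives 25.3 % of the charge, and larch holds 24.8 %.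

Readings and results stem from a simulated flask on assumed constants.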